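The data are calculated on assumed constants, noise included.

1.8% of over-reaction product against 45.2% of target: that ochre reading at 12.0 min opened the meeting on four set-ups for a single charge.

| setting | green | blue | ochre | red | alpha | gamma | eta | beta |
|---|---|---|---|---|---|---|---|---|
| substrate | 35 mM | 35 mM | 35 mM | 18 mM | 35 mM (fed, over 9.60 min) | 35 mM | 35 mM | 35 mM |
| reagent | 1.3 equiv | 1.3 equiv | 1.3 equiv | 1.3 equiv | 1.30 equiv | 1.30 equiv | 1.30 equiv (fed, over 9.60 min) | 1.30 equiv |
| free catalyst | 10 mol% | 5 mol% | 20 mol% | 10 mol% | 10 mol% | 10 mol% | 10 mol% | 10 mol% |
| remark | run made earlier | run made earlier | run made earlier | run made earlier | a stirred flask in which substrate is dosed at a steady rate over 9.60 min without added volume, worked up at 12 min | one stirred flow tank at steady state, fed with the mixture as stated, mean residence time 12 min | all but reagent at the start; reagent goes in evenly over 9.60 min, the run ends at 12 min | everything together in a closed stirred flask, run for 12 min |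
| time |  |  |  |  | 12 min |  | 12 min | 12 min |

- green (time / min: target / %, over-reaction product / %, substrate / %): 0.500: 0, 0.5, 96.2; 0.833: 0.5, 0.5, 94.2; 1.33: 1.8, 0, 90.9; 2.00: 3.5, 0, 88.2; 3.00: 6.0, 0.4, 86.1; 5.00: 12.9, 0, 81.4; 8.00: 18.3, 0.5, 74.0
- blue (time / min: target / %, over-reaction product / %, substrate / %): 1.50: 1.2, 0.1, 95.5; 3.00: 3.6, 0, 93.0; 5.00: 6.1, 0, 89.9; 6.00: 8.9, 0, 87.6; 8.00: 10.5, 0.7, 85.4; 10.0: 14.3, 0, 82.9; 12.0: 16.7, 1.0, 79.5
- ochre (time / min: target / %, over-reaction product / %, substrate / %): 0.667: 1.1, 0.1, 90.0; 2.00: 7.5, 0.7, 78.7; 3.00: 12.2, 0, 74.8; 5.00: 20.0, 0.5, 66.8; 8.00: 32.1, 1.2, 56.7; 10.0: 39.3, 1.1, 50.2; 12.0: 45.2, 1.8, 43.4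
- red (time / min: target / %, over-reaction product / %, substrate / %): 1.00: 1.3, 0, 95.5; 3.00: 5.3, 0, 88.7; 6.00: 11.0, 0.2, 82.9; 8.00: 15.3, 1.4, 78.6; 12.0: 22.8, 1.9, 71.1

(each reading ± 0.5 percentage points)

- the stated concentrations are those of everything mixed, before any reaction; amounts are the same in each set-up
- the analysis behind the earlier runs scatters by 0.5 percentage points, standard deviation
- candidate steps: reagent + free catalyst -> catalyst intermediate A; substrate + catalyst intermediate A -> catalyst intermediate B; catalyst intermediate B <-> by-product + catalyst intermediate C; catalyst intermediate C -> free catalyst + target; 2 catalyst intermediate A -> spent catalyst; target -> over-reaction product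
- the feed brings no volume worth counting
- the earlier runs were made in a closed, stirred flask

- the set-up with the highest share of target in all that became target or over-reaction product, at the outlet or at the end ("none" if the first two lie within 2 percentage points) (alpha / gamma / eta / beta / none)
- share of target in all that became target or over-reaction product, at the outlet or at the end, alpha
- share of target in all that became target or over-reaction product, at the outlet or at the end, gamma
- share of target in all that became target or over-reaction product, at the outlet or at the end, eta
- share of target in all that became target or over-reaction product, at the outlet or at the end, beta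

The analyst reported that in the green run target climbs in a nearly straight line after a lag, and two readings put that lag at 0.883 min.

The kineticist then integrated the one rate that matters. If the target fraction rises steadily and each bit of it is lost by a first-order step, the over-reaction fraction divided by the target fraction equals the rate constant times half the time since the lag. That half is the mean age of the target, in beta 5.56 min. The speed of making cancels, so she argued that the selectivity, the share asked for, depends on age and that ochre may lend its ratio to beta.

Its ratio gave a constant of 0.007164 min⁻¹, a reading uncertain by about a quarter, since one reading scatters by 0.5 percentage points.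

My own reckoning followed: beta keeps 96.2%. In gamma the mean age is the residence time 12 min, about twice that of beta, so gamma keeps 92.1%.

A colleague supposed that in a dosed flask making starts at mid-dose, 4.80 min; that gives 97.5%, which is more than beta by 1.3 points, less than the margin of 2 points. Gamma stayed lowest, and the meeting wrote down "none".

The forecast, reasoning that “Share depends only on how long target sits”, gave alpha 96.4%, gamma 92.3%, eta 97%, beta 96.2%, and as best none.

    reagent + free catalyst → catalyst intermediate A (k = 74.0 L mol⁻¹ min⁻¹)
    substrate + catalyst intermediate A → catalyst intermediate B (k = 68.0 L mol⁻¹ min⁻¹)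
    catalyst intermediate B ⇌ by-product + catalyst intermediate C (K = 0.0400 M, k = 15.0 min⁻¹)
    catalyst intermediate C → free catalyst + target (k = 0.450 min⁻¹)
    2 catalyst intermediate A → spent catalyst (k = 70.0 L mol⁻¹ min⁻¹)
    target → over-reaction product (k = 0.00430 min⁻¹)

The flask gives none as best, with alpha 97.9%, gamma 95.1%, eta 97.9% and beta 97.5%. With the loss of target to over-reaction product struck out, eta stands at 100%. Beta's mean age of 5.56 min, at the constant 0.0043 min⁻¹ of the last step above, gives a share of 97.7%, beside the flask's 97.5%. Eta left until 120 min shows a share of 68.5%, and at that same constant this is the survival of target roughly 88.0 min old.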